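In a closed flask the count of incoming ligand stays fixed: free plus bound equals the charge, and each form the complex takes other than starting complex, side product A among them, holds at least one. Wherever the ligand is charged below the complex it is the limiting reagent, and the fraction of starting complex left stands at or above the ligand floor, which is one minus [incoming ligand] over [starting complex] as charged.

| setting | delta | epsilon | alder | cedar |
|---|---|---|---|---|
| starting complex | 0.038 M | 0.086 M | 0.057 M | 0.057 M |
| incoming ligand | 0.0399 M | 0.0399 M | 0.0399 M | 0.0399 M |
| temperature | 15 °C | 28 °C | 20 °C | 35 °C |
| remark | run made earlier | run made earlier |  |  |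
| time |  |  | 40 min | 40 min |

| run | time / min | complex with one exchanged / % | starting complex / % | side product A / % | complex with three exchanged / % | side product B / % | complex with two exchanged / % |
|---|---|---|---|---|---|---|---|
| delta | 4.00 | 11.4 | 84.9 | 0 | 1.9 | 0.5 | 2.5 |
| delta | 8.00 | 19.9 | 75.9 | 1.9 | 0 | 0 | 2.3 |
| delta | 20.0 | 30.9 | 58.2 | 7.1 | 1.1 | 0.8 | 4.0 |
| delta | 50.0 | 31.6 | 37.6 | 21.2 | 3.2 | 0.6 | 6.6 |
| epsilon | 12.0 | 19.2 | 66.2 | 12.5 | 0 | 0 | 2.8 |
| epsilon | 25.0 | 10.7 | 60.5 | 22.9 | 1.7 | 0 | 2.4 |
| epsilon | 40.0 | 7.1 | 56.7 | 33.6 | 0 | 3.2 | 2.8 |
| epsilon | 50.0 | 4.7 | 56.0 | 36.6 | 0 | 2.8 | 0 |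

(standard deviation of a reading: 1 percentage point)

- what was read earlier has a scatter of 1 percentage point, one standard deviation

* which of these there is most of at the end, counted by the starting complex in it, alder (complex with two exchanged / side product A / starting complex / side product B / complex with one exchanged)
* which of these there is most of at the end, counted by the starting complex in it, cedar (complex with two exchanged / side product A / starting complex / side product B / complex with one exchanged)
* the largest of these amounts at the end, in percent of the starting complex charged, alder
* the largest of these amounts at the end, in percent of the starting complex charged, cedar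

Delta and epsilon carry the same [incoming ligand], 0.0399 M, and part on the complex charged and on the temperature. Epsilon, with 0.086 M, has a floor of 53.6 %, and its starting complex reads 56.7 % at 40.0 min and 56.0 % at 50.0 min, which is 2.4 percentage points above that floor. Delta, with 0.038 M, has a ligand-to-complex ratio of 1.05, so it has no floor above zero, and although it runs colder its starting complex goes from 58.2 % at 20.0 min to 37.6 % at 50.0 min. I therefore read epsilon's stop as the count of ligand, not as slowness.

Alder and cedar share a floor of 30.0 %. The reading at 40.0 min puts 72.4 % of epsilon's ligand charge in side product A, at one ligand each. Cedar is hotter than epsilon and holds more ligand per complex, so I carry that share over as an estimate, not a bound, and reckon about 50.7 % of side product A, which leaves less, 49.3 %, for the other forms together, starting complex among them, and so I name side product A first in cedar. Alder stands at 20 °C, near delta, with less ligand per complex than delta, so I name starting complex there. The forecast, on the same runs, holds that “ligand is also limiting in alder and cedar” and gives starting complex at 44 % in alder and side product A at 55 % in cedar.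

The flasks give starting complex at 47.8 % in alder and side product A at 53.0 % in cedar.

    starting complex + incoming ligand ⇌ leaving ligand + complex with one exchanged (K = 13.3, k = 0.0215 /M/s, Ea = 40.0 kJ/mol, ΔH = −13.0 kJ/mol)
    complex with one exchanged + incoming ligand ⇌ leaving ligand + complex with two exchanged (K = 1.30, k = 0.0116 /M/s, Ea = 62.0 kJ/mol, ΔH = −4.00 kJ/mol)
    complex with two exchanged + incoming ligand ⇌ leaving ligand + complex with three exchanged (K = 3.40, k = 0.0227 /M/s, Ea = 54.0 kJ/mol, ΔH = −24.0 kJ/mol)
    complex with three exchanged + incoming ligand ⇌ leaving ligand + complex with four exchanged (K = 2.49, k = 0.0160 /M/s, Ea = 60.0 kJ/mol, ΔH = −8.00 kJ/mol)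
    complex with one exchanged → side product A (k = 4.55 × 10⁻⁴ /s, Ea = 79.0 kJ/mol)
    leaving ligand + complex with three exchanged → side product B (k = 0.0235 /M/s, Ea = 69.0 kJ/mol)
    (constants at 20 °C)

Alder's starting complex stands 18 points above the floor at 40.0 min, with 14 % of the ligand still free, and at that moment the forward rate of the first exchange takes 4.2 times as much ligand as the forward rate of the second. Cedar, left until 400 min, has 0 % of its ligand free and 35.4 % of starting complex, 5.4 points above the floor, and its 2.70 % of side product B, with two ligands each beyond the one the floor counts, accounts for 5.4 points.

The readings are simulated from invented constants, and the scatter is random.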